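## Retrosynthetic overview
1. The target 18 is traced back, through 7-O-acetylation, 7-ketone reduction, 6-O-angeloylation and C6 enolate hydroxylation, to (12E)-labda-12,14-diene-7α,8α-diol 11.
2. Key disconnection at C13–C14 and C13–C16: 11 comes from the tricyclic dihydropyran 8. Its C13, a masked formyl carbon, is lithiated (acyl anion equivalent), takes up vinyl by a cuprate 1,2-metallate shift and is then methylated. This opens ring C, frees the 8α-OH and fixes the 12E geometry.
3. 8 comes from lactol 5 by C12–C13 Wittig homologation and cyclodehydration. 5 comes from 7α-hydroxysclareolide 4, which comes from the Δ7 ester 2 and (+)-sclareolide 1.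
4. Rings: the A/B decalin (C5, C9, C10) is bought in 1. The lactone ring is opened in step 1 and re-closed in step 2. The enol-ether ring C is built in step 5 and sacrificed in step 6.

Assumption: with labdane numbering, the SMILES decodes as the normal labdane series (5α-H, 9α-H, 10β-Me) with 6α-O-angelate (Z), 7β-OAc, 8α-OH/8β-Me and a 12E diene. This is the same absolute series as (+)-sclareolide.

## Route

Step 1
Reactants: 1 (+)-sclareolide
Product: 2 methyl 13,14,15,16-tetranorlabd-7-en-12-oate (5α-H, 9α-H, 10β-Me)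
Conditions: conc. H2SO4, MeOH, reflux; AgNO3–silica chromatography
Reagents that add atoms: methanol, CO
Why: Alkyl–oxygen opening of the tertiary lactone gives the C8 cation, Fischer esterification blocks re-lactonisation, and E1 loss of the axial 7α-H gives the trisubstituted Δ7 alkene as the main isomer, with C5, C9 and C10 untouched.

Step 2
Reactants: 2 methyl 13,14,15,16-tetranorlabd-7-en-12-oate
Product: 4 7α-hydroxysclareolide (7α-hydroxy-13,14,15,16-tetranorlabdan-12,8α-olide), via diol ester 3 (not isolated)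
Conditions: OsO4 (cat.), NMO, MeSO2NH2, acetone/t-BuOH/H2O, 40 °C; then p-TsOH (cat.), CH2Cl2, rt
Reagents that add atoms: N-methylmorpholine N-oxide, C[N+]1([O-])CCOCC1; water, O
Why: Upjohn dihydroxylation takes place on the α face because the axial C10 methyl screens the β face, which sets 8α-OH/8β-Me and a temporary 7α-OH, and the γ-hydroxy ester then lactonises to the trans-fused lactone.

Step 3
Reactants: 4 7α-hydroxysclareolide
Product: 5 8α,12-epoxy-13,14,15,16-tetranorlabdane-7α,12-diol (lactol, C12 anomers)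
Conditions: DIBAL-H (2.5 equiv), CH2Cl2, −78 °C; Rochelle salt
Reagents that add atoms: none
Why: Partial lactone reduction stops at the stable aluminium hemiacetal at −78 °C, and the new C12 centre is lost in the next step.

Step 4
Reactants: 5 lactol
Product: 6 13-methoxy-14,15,16-trinorlabd-12-ene-7α,8α-diol (E/Z enol ether)
Conditions: MeOCH2PPh3Cl, KOt-Bu, THF, 0 °C → rt
Reagents that add atoms: (methoxymethyl)triphenylphosphonium chloride, COC[P+](c1ccccc1)(c1ccccc1)c1ccccc1.[Cl-]
Why: Wittig methoxymethylenation of the ring-opened hydroxy-aldehyde tautomer adds C13 at the aldehyde oxidation level, and the alkene geometry is irrelevant because it is erased in step 5.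

Step 5
Reactants: 6 enol ether diol
Product: 8 8α,13-epoxy-14,15,16-trinorlabd-12-en-7α-ol (tricyclic dihydropyran), via methyl acetal 7 (not isolated)
Conditions: PPTS (cat.), toluene, reflux through 4 Å MS; Et3N quench
Reagents that add atoms: none
Why: Protonation at C12 gives the C13 oxocarbenium ion, the 8α-OH closes the six-membered cyclic acetal, and acid-catalysed loss of methanol, driven by its removal, gives the endocyclic enol ether with no stereocentre touched.

Step 6 (key step)
Reactants: 8 tricyclic dihydropyran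
Product: 11 (12E)-labda-12,14-diene-7α,8α-diol, via dilithio enol ether 9 (not isolated), via dienylcuprate 10 (not isolated)
Conditions: t-BuLi (2.2 equiv), THF, −78 → 0 °C; (CH2=CH)2CuMgBr [CH2=CHMgBr, CuBr·SMe2], Et2O/Me2S, −40 °C → rt; MeI (excess), DMPU, 0 °C → rt; aq NH4Cl/NH3
Reagents that add atoms: vinylmagnesium bromide, C=C[Mg]Br; iodomethane, CI
Why: Proposed new method: C13 is a masked formyl carbon (natural acceptor) turned into a donor by α-lithiation, so it can end up bonded to the acceptor carbon of MeI; on the mixed cuprate the vinyl ligand migrates from Cu to C13 anti to the departing C13–O8 bond (inversion at the carbenoid carbon), which puts vinyl trans to C11, expels the 8α-alkoxide and leaves Cu cis to C11, and MeI replaces Cu with retention to give only 12E; the closest known reaction type is the Fujisawa–Kocienski 1,2-metallate rearrangement of α-alkoxyalkenyl cuprates, established for alkyl, silyl and stannyl ligands on simple dihydrofurans and dihydropyrans.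

Step 7
Reactants: 11 (12E)-labda-12,14-diene-7α,8α-diol
Product: 12 (12E)-8α-hydroxylabda-12,14-dien-7-one
Conditions: (COCl)2, DMSO, CH2Cl2, −78 °C; Et3N, → 0 °C
Reagents that add atoms: none
Why: Swern oxidation takes the axial secondary 7α-OH to the ketone without glycol cleavage and leaves the tertiary alcohol and the diene alone.

Step 8
Reactants: 12 (12E)-8α-hydroxylabda-12,14-dien-7-one
Product: 13 (12E)-6α,8α-dihydroxylabda-12,14-dien-7-one
Conditions: KHMDS (2.5 equiv), THF, −78 → −40 °C; 2-(phenylsulfonyl)-3-phenyloxaziridine, −78 °C; aq NH4Cl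
Reagents that add atoms: 2-(phenylsulfonyl)-3-phenyloxaziridine, O=S(=O)(c1ccccc1)N1OC1c1ccccc1
Why: In this Davis enolate hydroxylation C8 is quaternary so only C6 can enolise, the β face is closed by the axial methyls on C4, C8 and C10 so oxygen arrives from the α face, and 6α (equatorial) is also the thermodynamic epimer.

Step 9
Reactants: 13 (12E)-6α,8α-dihydroxylabda-12,14-dien-7-one; 14 angelic acid
Product: 16 (12E)-6α-angeloyloxy-8α-hydroxylabda-12,14-dien-7-one, via mixed anhydride 15 (not isolated)
Conditions: 14, 2,4,6-Cl3C6H2COCl, Et3N, toluene, rt; then 13, 80 °C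
Reagents that add atoms: angelic acid 14, C/C=C(/C)C(=O)O
Why: Yamaguchi-type mixed-anhydride esterification without a nucleophilic catalyst acylates the only secondary OH, the tertiary 8-OH being inert, and avoids the addition–elimination path that turns angelate into tiglate.

Step 10
Reactants: 16 (12E)-6α-angeloyloxy-8α-hydroxylabda-12,14-dien-7-one
Product: 17 (12E)-6α-angeloyloxylabda-12,14-diene-7β,8α-diol
Conditions: NaBH4, CeCl3·7H2O, MeOH/THF, −78 °C
Reagents that add atoms: none
Why: In this Luche reduction hydride attacks axially from the α face because the adjacent axial 8β-methyl blocks the β face, giving the equatorial 7β-OH, while the cold, non-basic medium suppresses 6→7 acyl migration and spares the enoate.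

Step 11
Reactants: 17 (12E)-6α-angeloyloxylabda-12,14-diene-7β,8α-diol
Product: 18 target, (12E)-7β-acetoxy-6α-angeloyloxy-labda-12,14-dien-8α-ol
Conditions: Ac2O, DMAP (cat.), pyridine, rt → 40 °C
Reagents that add atoms: acetic anhydride, CC(=O)OC(C)=O
Why: DMAP-catalysed acetylation reaches the only secondary OH left, and the tertiary 8α-OH does not react under these conditions.

## Compound list
1 | (+)-sclareolide | O=C1C[C@H]2[C@](C)(O1)CC[C@H]3C(C)(C)CCC[C@@]32C | starting material
2 | methyl 13,14,15,16-tetranorlabd-7-en-12-oate | COC(=O)C[C@H]1C(C)=CC[C@H]2C(C)(C)CCC[C@@]21C | intermediate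
3 | methyl 7α,8α-dihydroxy-13,14,15,16-tetranorlabdan-12-oate | COC(=O)C[C@H]1[C@](C)(O)[C@H](O)C[C@H]2C(C)(C)CCC[C@@]21C | intermediate (not isolated)
4 | 7α-hydroxysclareolide | O=C1C[C@H]2[C@](C)(O1)[C@H](O)C[C@H]3C(C)(C)CCC[C@@]32C | intermediate
5 | 8α,12-epoxy-13,14,15,16-tetranorlabdane-7α,12-diol (lactol, anomers) | OC1C[C@H]2[C@](C)(O1)[C@H](O)C[C@H]3C(C)(C)CCC[C@@]32C | intermediate
6 | 13-methoxy-14,15,16-trinorlabd-12-ene-7α,8α-diol (E/Z) | COC=CC[C@H]1[C@](C)(O)[C@H](O)C[C@H]2C(C)(C)CCC[C@@]21C | intermediate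
7 | 13-methoxy-8α,13-epoxy-14,15,16-trinorlabdan-7α-ol (C13 epimers) | COC1CC[C@H]2[C@](C)(O1)[C@H](O)C[C@H]3C(C)(C)CCC[C@@]32C | intermediate (not isolated)
8 | 8α,13-epoxy-14,15,16-trinorlabd-12-en-7α-ol | C1=CC[C@H]2[C@](C)(O1)[C@H](O)C[C@H]3C(C)(C)CCC[C@@]32C | intermediate
9 | 13-lithio-8α,13-epoxy-14,15,16-trinorlabd-12-ene, lithium 7α-alkoxide | [Li]C1=CC[C@H]2[C@](C)(O1)[C@H](O[Li])C[C@H]3C(C)(C)CCC[C@@]32C | intermediate (not isolated)
10 | 13-cuprio-16-norlabda-12,14-diene-7α,8α-diolate (vinyl trans to C11; drawn as the organocopper, second ligand omitted) | C=C/C([Cu])=C/C[C@H]1[C@](C)(O[Li])[C@H](O[Li])C[C@H]2C(C)(C)CCC[C@@]21C | intermediate (not isolated)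
11 | (12E)-labda-12,14-diene-7α,8α-diol | C=C/C(C)=C/C[C@H]1[C@](C)(O)[C@H](O)C[C@H]2C(C)(C)CCC[C@@]21C | intermediate
12 | (12E)-8α-hydroxylabda-12,14-dien-7-one | C=C/C(C)=C/C[C@H]1[C@](C)(O)C(=O)C[C@H]2C(C)(C)CCC[C@@]21C | intermediate
13 | (12E)-6α,8α-dihydroxylabda-12,14-dien-7-one | C=C/C(C)=C/C[C@H]1[C@](C)(O)C(=O)[C@H](O)[C@H]2C(C)(C)CCC[C@@]21C | intermediate
14 | angelic acid, (Z)-2-methylbut-2-enoic acid | C/C=C(/C)C(=O)O | starting material
15 | angelic 2,4,6-trichlorobenzoic anhydride | C/C=C(/C)C(=O)OC(=O)c1c(Cl)cc(Cl)cc1Cl | intermediate (not isolated)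
16 | (12E)-6α-angeloyloxy-8α-hydroxylabda-12,14-dien-7-one | C=C/C(C)=C/C[C@H]1[C@](C)(O)C(=O)[C@H](OC(=O)/C(C)=C\C)[C@H]2C(C)(C)CCC[C@@]21C | intermediate
17 | (12E)-6α-angeloyloxylabda-12,14-diene-7β,8α-diol | C=C/C(C)=C/C[C@H]1[C@](C)(O)[C@@H](O)[C@H](OC(=O)/C(C)=C\C)[C@H]2C(C)(C)CCC[C@@]21C | intermediate
18 | (12E)-7β-acetoxy-6α-angeloyloxylabda-12,14-dien-8α-ol (CNP0553436.1) | C=C/C(C)=C/C[C@H]1[C@](C)(O)[C@@H](OC(C)=O)[C@H](OC(=O)/C(C)=C\C)[C@H]2C(C)(C)CCC[C@@]21C | target

## Step count and risks
Total steps: 11. Longest linear sequence: 11 (1 → 18). No protecting groups are used.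

**Step 6** is the most likely to fail. Vinyl may migrate poorly, or methylation of the mixed cuprate may be incomplete. The fallback drops the metallate chemistry. It sets out from lactol 5 and returns at 11. Compound 5 is heated with 2-(triphenylphosphoranylidene)propanal in toluene at 90 °C, which gives by an E-selective stabilised Wittig reaction (12E)-7α,8α-dihydroxy-15-norlabd-12-en-14-al F3. Methylenation of this enal with Ph3P=CH2 in THF at 0 °C gives 11. Compounds 6–10 are bypassed.

**Step 1** is at risk in the regiochemistry of the E1 dehydration (Δ7 against Δ8(9) and Δ8(17)). The fallback sets out from 1 and returns at 2. Compound 1 is saponified (KOH, MeOH) and the carboxylate is methylated (MeI, DMF) to methyl 8α-hydroxy-13,14,15,16-tetranorlabdan-12-oate F1. SOCl2/pyridine at −78 °C removes a methyl proton from the equatorial chlorosulfite and gives cleanly the exocyclic alkene methyl 13,14,15,16-tetranorlabd-8(17)-en-12-oate F2. RhCl3·3H2O (cat.) in refluxing EtOH then moves the double bond into the ring to the trisubstituted position, which is 2.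

**Step 9** is at risk because the 6α-OH is hindered by the peri methyl group and the angelate can isomerise to the tiglate. The fallback builds the Z-enoate on the substrate. It sets out from 13 and returns at 18.
- Compound 13 is esterified (DCC, DMAP cat.) with 2-[bis(2,2,2-trifluoroethoxy)phosphoryl]propanoic acid to the 6α-phosphonopropionate ketone F4.
- Reduction as in step 10 gives the 7β-alcohol F5.
- Acetylation as in step 11 gives the 7β-acetate F6.
- A Still–Gennari olefination of F6 (KHMDS, 18-crown-6, THF, −78 °C, acetaldehyde) closes the sequence and gives the Z-configured angelate 18.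
- Base is used only after the ketone is gone, so no intramolecular olefination to a butenolide can occur.

## Further compounds
F1 | step 1 | methyl 8α-hydroxy-13,14,15,16-tetranorlabdan-12-oate | COC(=O)C[C@H]1[C@](C)(O)CC[C@H]2C(C)(C)CCC[C@@]21C
F2 | step 1 | methyl 13,14,15,16-tetranorlabd-8(17)-en-12-oate | COC(=O)C[C@H]1C(=C)CC[C@H]2C(C)(C)CCC[C@@]21C
F3 | step 6 | (12E)-7α,8α-dihydroxy-15-norlabd-12-en-14-al | O=C/C(C)=C/C[C@H]1[C@](C)(O)[C@H](O)C[C@H]2C(C)(C)CCC[C@@]21C
F4 | step 9 | (12E)-6α-{2-[bis(2,2,2-trifluoroethoxy)phosphoryl]propanoyloxy}-8α-hydroxylabda-12,14-dien-7-one | C=C/C(C)=C/C[C@H]1[C@](C)(O)C(=O)[C@H](OC(=O)C(C)P(=O)(OCC(F)(F)F)OCC(F)(F)F)[C@H]2C(C)(C)CCC[C@@]21C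
F5 | step 9 | (12E)-6α-{2-[bis(2,2,2-trifluoroethoxy)phosphoryl]propanoyloxy}labda-12,14-diene-7β,8α-diol | C=C/C(C)=C/C[C@H]1[C@](C)(O)[C@@H](O)[C@H](OC(=O)C(C)P(=O)(OCC(F)(F)F)OCC(F)(F)F)[C@H]2C(C)(C)CCC[C@@]21C
F6 | step 9 | (12E)-7β-acetoxy-6α-{2-[bis(2,2,2-trifluoroethoxy)phosphoryl]propanoyloxy}labda-12,14-dien-8α-ol | C=C/C(C)=C/C[C@H]1[C@](C)(O)[C@@H](OC(C)=O)[C@H](OC(=O)C(C)P(=O)(OCC(F)(F)F)OCC(F)(F)F)[C@H]2C(C)(C)CCC[C@@]21C
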